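The runs are simulated on assumed constants; noise was put on by code.

I had no rate constants for this flask, just three product curves from earlier runs, so my reckoning had to come from their shapes.

| flask | substrate | reagent | free catalyst | remark |
|---|---|---|---|---|
| maple | 0.13 M | 3 equiv | 2 mol% | run made earlier |
| birch | 0.30 M | 3 equiv | 2 mol% | run made earlier |
| oak | 0.20 M | 3 equiv | 4 mol% | run made earlier |
| flask | 0.20 M | 3.00 equiv | 2 mol% |  |

- maple (time / min: product / %): 6.00: 1.5; 15.0: 1.2; 20.0: 1.3; 30.0: 2.9; 40.0: 4.0; 50.0: 4.1
- birch (time / min: product / %): 4.00: 0.7; 6.00: 0; 8.00: 0; 15.0: 0.8; 20.0: 1.8; 30.0: 3.7; 50.0: 8.7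
- oak (time / min: product / %): 4.00: 0; 12.0: 2.8; 20.0: 5.7; 30.0: 8.7; 50.0: 17.3

(scatter of a reading: 0.5 percentage points)

- what has left substrate counts as converted, also if it is not yet product

- apparent order in free catalyst when 5.0% of the substrate are converted (percent change of the rate of making product for one percent more free catalyst charged)

Birch and oak start flat: birch read 0% at 8.00 min, and oak read 0% at 4.00 min. Then comes a knee, and oak, with twice the catalyst of the flask, had 2.8% at 12.0 min. Birch and oak were still climbing at their last readings, 8.7% and 17.3% of the charge, so neither showed a level.

Oak has the flask's substrate and reagent charge, so I took as the zero of my scale the case where catalyst merely sets the pace. On that zero case the flask's curve is oak's stretched to twice the time, with equal product at equal loading times time, and the order is exactly one. Any departure from equal product measures the departure from one: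

oak at 25.0 min, mean of its neighbouring readings: 7.20%

flask at 50.0 min, my estimate between maple and birch on a log scale of substrate: 6.04%

order: 1.25

I call this the stretch order: one plus the base-two logarithm of oak's product over the flask's estimated product at equal loading times time. It is a reading, and it carries the scatter of its points.

The forecast said 1.35, on the ground that “Doubling the catalyst therefore raises the rate about 2.5-fold”. My 1.25 is lower, and I committed to mine.

The flask gave 0.83.

    reagent + catalyst intermediate → free catalyst + product (k = 0.0787 L mol⁻¹ s⁻¹)
    free catalyst + open intermediate ⇌ catalyst intermediate (K = 6.16 L mol⁻¹, k = 0.250 L mol⁻¹ s⁻¹)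
    substrate + free catalyst → free catalyst + open intermediate (k = 2.19 L mol⁻¹ s⁻¹)
    reagent + free catalyst ⇌ idle complex, settled at all times (K = 19.9 L mol⁻¹)

That is 0.170 below the zero of my scale, while my stretch order stood 0.250 above it. In the flask the 5.0% conversion came at 1.26 min, earlier than the 50.0 min at which I estimated the flask's product, and my stretch order belongs to that later part. In the flask reagent parks free catalyst as idle complex, an off-cycle form holding 91.6% of the catalyst at 4.00 min. The same flask run without that parking gave an order of 0.16 in place of 0.83.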